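**Retrosynthetic overview**
1. Target 34 ⇐ triol 32 (formylation of the primary OH, then acetylation of the two secondary OH) ⇐ bis-silyl ether 31.
2. Ring B is closed last: intramolecular Heck reaction of vinyl bromide 30 forms C8–C8a, the cis ring fusion and the C1=C2 alkene in one step.
3. 30 ⇐ ketone 29 ⇐ late C6–C7 union of dithiane 16 (fragment 1: ring A plus C5/C6; 23 heavy atoms) with allylic bromide 26 (fragment 2: C7, C8 and the side chain; 15 heavy atoms) by Corey–Seebach alkylation.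
4. Fragment 1: ring A is made first (Brown crotylation, then RCM); the C4a–C5 bond and the C5 methyl centre come from an Ireland–Claisen rearrangement. Fragment 2: the tetrasubstituted alkene geometry is locked in a bromobutenolide ring before opening.
5. Ring order: ring A (step 2), then ring B (step 21).

Assumption: locants in the text are those of the octahydronaphthalene core of 34 (C1=C2 ring alkene, C3 and C6 acetoxy carbons, C5 methyl carbon, C8 alkylidene carbon, C4a/C8a ring fusion).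

**Fragment 1**

Step 1
Reactants: 1 pent-4-enal; 2 (Z)-but-2-ene
Product: 5 (3S,4S)-3-methylocta-1,7-dien-4-ol, via (Z)-but-2-en-1-ylpotassium 3 (not isolated), via (Z)-crotylbis(isopinocampheyl)borane 4 (not isolated)
Conditions: 2, KOt-Bu, n-BuLi, THF, −78 → −45 °C; (+)-Ipc2BOMe [from (−)-α-pinene], −78 °C; BF3·OEt2; 1, −78 °C; NaOH, H2O2
Reagents that add atoms: none
Why: Brown crotylboration through a closed Zimmerman–Traxler chair, so the Z-crotyl geometry gives the syn pair and the isopinocampheyl groups direct attack to the re face of the aldehyde, setting both centres (3S,4S).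

Step 2
Reactants: 5 (3S,4S)-3-methylocta-1,7-dien-4-ol
Product: 6 (1S,2S)-2-methylcyclohex-3-en-1-ol
Conditions: second-generation Grubbs catalyst (2 mol %), CH2Cl2, 40 °C
Reagents that add atoms: none
Why: Ring-closing metathesis of the 1,7-diene gives ring A with loss of ethene and leaves both stereocentres untouched.

Step 3
Reactants: 6 (1S,2S)-2-methylcyclohex-3-en-1-ol
Product: 7 (1S,2R,3S,6R)-2-methyl-7-oxabicyclo[4.1.0]heptan-3-ol
Conditions: VO(acac)2 (2 mol %), t-BuOOH, CH2Cl2, 0 °C → rt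
Reagents that add atoms: tert-butyl hydroperoxide, CC(C)(C)OO
Why: Hydroxyl-directed (Sharpless–Michaelson) epoxidation delivers oxygen to the face of the homoallylic OH, which is also the face anti to the allylic methyl group, so the epoxide is cis to OH.

Step 4
Reactants: 7 (1S,2R,3S,6R)-2-methyl-7-oxabicyclo[4.1.0]heptan-3-ol
Product: 8 tert-butyldimethyl{[(1S,2S,3S,6R)-2-methyl-7-oxabicyclo[4.1.0]heptan-3-yl]oxy}silane
Conditions: TBSCl, imidazole, DMF, 0 °C → rt
Reagents that add atoms: tert-butyldimethylsilyl chloride, CC(C)(C)[Si](C)(C)Cl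
Why: Standard silylation protects the secondary alcohol before the strongly basic steps.

Step 5
Reactants: 8 tert-butyldimethyl{[(1S,2S,3S,6R)-2-methyl-7-oxabicyclo[4.1.0]heptan-3-yl]oxy}silane
Product: 9 (1R,5S,6S)-5-[(tert-butyldimethylsilyl)oxy]-6-methylcyclohex-2-en-1-ol
Conditions: LiN(i-Pr)2 (3 equiv), Et2O, 0 °C → reflux
Reagents that add atoms: none
Why: Lithium amide epoxide-to-allylic-alcohol rearrangement (syn β-elimination) removes a proton from the unhindered ring CH2 and not from the crowded methine, so the oxygen stays on the carbon next to the methyl-bearing centre with its configuration intact.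

Step 6
Reactants: 9 (1R,5S,6S)-5-[(tert-butyldimethylsilyl)oxy]-6-methylcyclohex-2-en-1-ol; 10 propanoyl chloride
Product: 11 (1R,5S,6S)-5-[(tert-butyldimethylsilyl)oxy]-6-methylcyclohex-2-en-1-yl propanoate
Conditions: pyridine, DMAP (cat.), CH2Cl2, 0 °C
Reagents that add atoms: none
Why: Simple O-acylation installs the three-carbon unit (future C5, its methyl group and C6) as an allylic ester.

Step 7
Reactants: 11 (1R,5S,6S)-5-[(tert-butyldimethylsilyl)oxy]-6-methylcyclohex-2-en-1-yl propanoate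
Product: 14 (2S)-2-[(1R,4S,5S)-5-[(tert-butyldimethylsilyl)oxy]-4-methylcyclohex-2-en-1-yl]propan-1-ol, via (Z)-silyl ketene acetal 12 (not isolated), via trimethylsilyl ester 13 (not isolated)
Conditions: LiN(i-Pr)2, THF–DMPU (4:1), −78 °C; TMSCl; −78 → 65 °C; then LiAlH4, 0 °C
Reagents that add atoms: none
Why: Ireland–Claisen rearrangement: enolisation in THF–DMPU gives the (Z)-silyl ketene acetal, which rearranges suprafacially through the boat-like transition state favoured for cyclohexenyl esters, so the new C–C bond forms on the face that carried the ester oxygen (ring centre R) and the methyl-bearing centre becomes S; the silyl ester is reduced in the same flask.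

Step 8
Reactants: 14 (2S)-2-[(1R,4S,5S)-5-[(tert-butyldimethylsilyl)oxy]-4-methylcyclohex-2-en-1-yl]propan-1-ol
Product: 15 (2S)-2-[(1R,4S,5S)-5-[(tert-butyldimethylsilyl)oxy]-4-methylcyclohex-2-en-1-yl]propanal
Conditions: Dess–Martin periodinane, NaHCO3, CH2Cl2, 0 °C
Reagents that add atoms: none
Why: Buffered Dess–Martin oxidation gives the α-branched aldehyde without epimerisation.

Step 9
Reactants: 15 (2S)-2-[(1R,4S,5S)-5-[(tert-butyldimethylsilyl)oxy]-4-methylcyclohex-2-en-1-yl]propanal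
Product: 16 2-{(1S)-1-[(1R,4S,5S)-5-[(tert-butyldimethylsilyl)oxy]-4-methylcyclohex-2-en-1-yl]ethyl}-1,3-dithiane
Conditions: HS(CH2)3SH, BF3·OEt2, CH2Cl2, −40 → −20 °C
Reagents that add atoms: propane-1,3-dithiol, SCCCS
Why: Lewis-acid thioacetalisation at low temperature turns the aldehyde carbon (future C6) into an acyl-anion equivalent (Corey–Seebach umpolung) without touching the neighbouring centre.

**Fragment 2**

Step 10
Reactants: 17 methyl 3-methylbut-2-enoate
Product: 18 methyl 4-bromo-3-methylbut-2-enoate (E/Z mixture)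
Conditions: NBS, (PhCO2)2 (cat.), CCl4, reflux
Reagents that add atoms: N-bromosuccinimide, O=C1CCC(=O)N1Br
Why: Wohl–Ziegler allylic bromination functionalises one γ-methyl group.

Step 11
Reactants: 18 methyl 4-bromo-3-methylbut-2-enoate (E/Z mixture)
Product: 19 4-methylfuran-2(5H)-one
Conditions: neat, 150 °C (MeBr distils off)
Reagents that add atoms: none
Why: Thermal lactonisation: the Z isomer cyclises by O-alkylation with loss of bromomethane while the E isomer equilibrates under the conditions.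

Step 12
Reactants: 19 4-methylfuran-2(5H)-one
Product: 21 3-bromo-4-methylfuran-2(5H)-one, via trans-dibromolactone 20 (not isolated)
Conditions: Br2, CCl4, 60 °C; then Et3N, 0 °C
Reagents that add atoms: bromine, BrBr
Why: Bromine addition followed by E1cB loss of HBr from the acidic α-position gives the α-bromobutenolide, whose ring holds Br cis to the methyl group and the carbonyl carbon cis to the CH2O carbon.

Step 13
Reactants: 21 3-bromo-4-methylfuran-2(5H)-one
Product: 22 (2E)-2-bromo-4-hydroxy-N-methoxy-N,3-dimethylbut-2-enamide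
Conditions: MeNH(OMe)·HCl, i-PrMgCl, THF, −20 → 0 °C
Reagents that add atoms: N,O-dimethylhydroxylamine hydrochloride, Cl.CNOC
Why: Weinreb aminolysis opens the lactone at the acyl carbon, differentiating the two ends of the alkene while keeping the ring-derived geometry.

Step 14
Reactants: 22 (2E)-2-bromo-4-hydroxy-N-methoxy-N,3-dimethylbut-2-enamide
Product: 23 (2E)-2-bromo-4-[(tert-butyldimethylsilyl)oxy]-N-methoxy-N,3-dimethylbut-2-enamide
Conditions: TBSCl, imidazole, DMF, 0 °C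
Reagents that add atoms: tert-butyldimethylsilyl chloride, CC(C)(C)[Si](C)(C)Cl
Why: Silylation of the primary alcohol (the future formate oxygen) prevents relactonisation.

Step 15
Reactants: 23 (2E)-2-bromo-4-[(tert-butyldimethylsilyl)oxy]-N-methoxy-N,3-dimethylbut-2-enamide
Product: 24 (2E)-2-bromo-4-[(tert-butyldimethylsilyl)oxy]-3-methylbut-2-enal
Conditions: i-Bu2AlH, THF, −78 °C
Reagents that add atoms: none
Why: Weinreb amide reduction stops at the aldehyde through the chelated tetrahedral intermediate.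

Step 16
Reactants: 24 (2E)-2-bromo-4-[(tert-butyldimethylsilyl)oxy]-3-methylbut-2-enal
Product: 25 (2E)-2-bromo-4-[(tert-butyldimethylsilyl)oxy]-3-methylbut-2-en-1-ol
Conditions: NaBH4, CeCl3·7H2O, MeOH, −40 °C
Reagents that add atoms: none
Why: Luche 1,2-reduction gives the allylic alcohol without conjugate reduction or alkene isomerisation.

Step 17
Reactants: 25 (2E)-2-bromo-4-[(tert-butyldimethylsilyl)oxy]-3-methylbut-2-en-1-ol
Product: 26 tert-butyl{[(2E)-3,4-dibromo-2-methylbut-2-en-1-yl]oxy}dimethylsilane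
Conditions: CBr4, PPh3, CH2Cl2, 0 °C
Reagents that add atoms: tetrabromomethane, BrC(Br)(Br)Br
Why: Appel bromination proceeds by SN2 at the primary carbon; allylic transposition is blocked because the other alkene terminus is fully substituted.

**Coupling and completion**

Step 18
Reactants: 16 2-{(1S)-1-[(1R,4S,5S)-5-[(tert-butyldimethylsilyl)oxy]-4-methylcyclohex-2-en-1-yl]ethyl}-1,3-dithiane; 26 tert-butyl{[(2E)-3,4-dibromo-2-methylbut-2-en-1-yl]oxy}dimethylsilane
Product: 28 2-[(2E)-2-bromo-4-[(tert-butyldimethylsilyl)oxy]-3-methylbut-2-en-1-yl]-2-{(1S)-1-[(1R,4S,5S)-5-[(tert-butyldimethylsilyl)oxy]-4-methylcyclohex-2-en-1-yl]ethyl}-1,3-dithiane, via 2-lithiodithiane 27 (not isolated)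
Conditions: t-BuLi, THF–HMPA (10:1), −78 °C; then 26, −78 → −40 °C
Reagents that add atoms: none
Why: Corey–Seebach alkylation: the 2-lithio-1,3-dithiane displaces the primary allylic bromide (SN2), joining the two fragments at the C6–C7 bond without touching a stereocentre or the vinyl bromide.

Step 19
Reactants: 28 (the alkylated dithiane)
Product: 29 (2S,5E)-5-bromo-7-[(tert-butyldimethylsilyl)oxy]-2-[(1R,4S,5S)-5-[(tert-butyldimethylsilyl)oxy]-4-methylcyclohex-2-en-1-yl]-6-methylhept-5-en-3-one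
Conditions: MeI, CaCO3, MeCN–H2O (9:1), 40 °C
Reagents that add atoms: water, O
Why: S-Methylation and hydrolysis unmask the ketone under near-neutral conditions, which protects the α-centre and the β,γ-alkene position.

Step 20
Reactants: 29 (the ketone)
Product: 30 (2S,3S,5E)-5-bromo-7-[(tert-butyldimethylsilyl)oxy]-2-[(1R,4S,5S)-5-[(tert-butyldimethylsilyl)oxy]-4-methylcyclohex-2-en-1-yl]-6-methylhept-5-en-3-ol
Conditions: (R)-2-methyl-CBS-oxazaborolidine (0.5 equiv), catecholborane, toluene, −78 °C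
Reagents that add atoms: none
Why: Corey–Bakshi–Shibata reduction: the (R)-oxazaborolidine places the α-branched substituent as the large group and delivers hydride to give the 3S carbinol (future C6) under catalyst control, overriding the substrate's Felkin–Anh preference for the 3R epimer.

Step 21
Reactants: 30 (the 3S alcohol)
Product: 31 (3S,4aR,5S,6S,8E,8aR)-3-[(tert-butyldimethylsilyl)oxy]-8-{1-[(tert-butyldimethylsilyl)oxy]propan-2-ylidene}-2,5-dimethyl-3,4,4a,5,6,7,8,8a-octahydronaphthalen-6-ol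
Conditions: Pd(OAc)2 (10 mol %), PPh3 (30 mol %), Ag2CO3 (2 equiv), MeCN, 80 °C
Reagents that add atoms: none
Why: Intramolecular Heck reaction: zerovalent palladium inserts into the vinyl bromide with retention, 6-exo syn-carbopalladation of the ring alkene occurs from the face of the tether (cis fusion, C8a set as R), and syn β-hydride elimination towards the methyl-bearing carbon gives the C1=C2 alkene.

Step 22
Reactants: 31 (the bis-silyl ether)
Product: 32 (3S,4aR,5S,6S,8E,8aR)-8-(1-hydroxypropan-2-ylidene)-2,5-dimethyl-3,4,4a,5,6,7,8,8a-octahydronaphthalene-3,6-diol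
Conditions: Bu4NF, THF, 0 °C → rt
Reagents that add atoms: none
Why: Fluoride-mediated desilylation frees both silyl-protected hydroxyl groups.

Step 23
Reactants: 32 (the triol)
Product: 33 (E)-2-[(3S,4aR,5S,6S,8aR)-3,6-dihydroxy-2,5-dimethyl-3,4,4a,5,6,7,8,8a-octahydronaphthalen-8-ylidene]propyl formate
Conditions: HCO2H (1.1 equiv), DCC (1.1 equiv), DMAP (5 mol %), CH2Cl2, −30 °C
Reagents that add atoms: formic acid, OC=O
Why: Steglich-type formylation at low temperature is selective for the unhindered primary allylic alcohol over the two secondary alcohols.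

Step 24
Reactants: 33 (the formate diol)
Product: 34 (E)-2-[(3S,4aR,5S,6S,8aR)-3,6-diacetoxy-2,5-dimethyl-3,4,4a,5,6,7,8,8a-octahydronaphthalen-8-ylidene]propyl formate (CNP0262962.2)
Conditions: Ac2O, pyridine, DMAP (cat.), CH2Cl2, 0 °C → rt
Reagents that add atoms: acetic anhydride, CC(=O)OC(C)=O
Why: Acetylation of the two secondary alcohols completes the target without disturbing the formate or any stereocentre.

**Compound list**
1 | pent-4-enal | C=CCCC=O | starting material
2 | (Z)-but-2-ene | C/C=C\C | starting material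
3 | (Z)-but-2-en-1-ylpotassium | C/C=C\C[K] | intermediate
4 | (Z)-crotylbis(isopinocampheyl)borane, Ipc from (−)-α-pinene | C/C=C\CB([C@H]1C[C@H]2C[C@@H]([C@@H]1C)C2(C)C)[C@H]1C[C@H]2C[C@@H]([C@@H]1C)C2(C)C | intermediate
5 | (3S,4S)-3-methylocta-1,7-dien-4-ol | C=C[C@H](C)[C@@H](O)CCC=C | intermediate
6 | (1S,2S)-2-methylcyclohex-3-en-1-ol | O[C@H]1CCC=C[C@@H]1C | intermediate
7 | (1S,2R,3S,6R)-2-methyl-7-oxabicyclo[4.1.0]heptan-3-ol | O[C@H]1CC[C@H]2O[C@H]2[C@@H]1C | intermediate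
8 | tert-butyldimethyl{[(1S,2S,3S,6R)-2-methyl-7-oxabicyclo[4.1.0]heptan-3-yl]oxy}silane | CC(C)(C)[Si](C)(C)O[C@H]1CC[C@H]2O[C@H]2[C@@H]1C | intermediate
9 | (1R,5S,6S)-5-[(tert-butyldimethylsilyl)oxy]-6-methylcyclohex-2-en-1-ol | O[C@@H]1C=CC[C@H](O[Si](C)(C)C(C)(C)C)[C@H]1C | intermediate
10 | propanoyl chloride | CCC(Cl)=O | starting material
11 | (1R,5S,6S)-5-[(tert-butyldimethylsilyl)oxy]-6-methylcyclohex-2-en-1-yl propanoate | CCC(=O)O[C@@H]1C=CC[C@H](O[Si](C)(C)C(C)(C)C)[C@H]1C | intermediate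
12 | (Z)-O-trimethylsilyl ketene acetal of 11 | C/C=C(\O[Si](C)(C)C)O[C@@H]1C=CC[C@H](O[Si](C)(C)C(C)(C)C)[C@H]1C | intermediate
13 | trimethylsilyl (2S)-2-[(1R,4S,5S)-5-[(tert-butyldimethylsilyl)oxy]-4-methylcyclohex-2-en-1-yl]propanoate | C[C@H](C(=O)O[Si](C)(C)C)[C@H]1C=C[C@H](C)[C@@H](O[Si](C)(C)C(C)(C)C)C1 | intermediate
14 | (2S)-2-[(1R,4S,5S)-5-[(tert-butyldimethylsilyl)oxy]-4-methylcyclohex-2-en-1-yl]propan-1-ol | OC[C@@H](C)[C@H]1C=C[C@H](C)[C@@H](O[Si](C)(C)C(C)(C)C)C1 | intermediate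
15 | (2S)-2-[(1R,4S,5S)-5-[(tert-butyldimethylsilyl)oxy]-4-methylcyclohex-2-en-1-yl]propanal | O=C[C@@H](C)[C@H]1C=C[C@H](C)[C@@H](O[Si](C)(C)C(C)(C)C)C1 | intermediate
16 | 2-{(1S)-1-[(1R,4S,5S)-5-[(tert-butyldimethylsilyl)oxy]-4-methylcyclohex-2-en-1-yl]ethyl}-1,3-dithiane | C[C@H](C1SCCCS1)[C@H]2C=C[C@H](C)[C@@H](O[Si](C)(C)C(C)(C)C)C2 | intermediate
17 | methyl 3-methylbut-2-enoate | COC(=O)C=C(C)C | starting material
18 | methyl 4-bromo-3-methylbut-2-enoate (E/Z mixture) | COC(=O)C=C(C)CBr | intermediate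
19 | 4-methylfuran-2(5H)-one | CC1=CC(=O)OC1 | intermediate
20 | trans-3,4-dibromo-4-methyloxolan-2-one (racemic, one enantiomer drawn) | C[C@]1(Br)COC(=O)[C@@H]1Br | intermediate
21 | 3-bromo-4-methylfuran-2(5H)-one | CC1=C(Br)C(=O)OC1 | intermediate
22 | (2E)-2-bromo-4-hydroxy-N-methoxy-N,3-dimethylbut-2-enamide | CON(C)C(=O)/C(Br)=C(/C)CO | intermediate
23 | (2E)-2-bromo-4-[(tert-butyldimethylsilyl)oxy]-N-methoxy-N,3-dimethylbut-2-enamide | CON(C)C(=O)/C(Br)=C(/C)CO[Si](C)(C)C(C)(C)C | intermediate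
24 | (2E)-2-bromo-4-[(tert-butyldimethylsilyl)oxy]-3-methylbut-2-enal | O=C/C(Br)=C(/C)CO[Si](C)(C)C(C)(C)C | intermediate
25 | (2E)-2-bromo-4-[(tert-butyldimethylsilyl)oxy]-3-methylbut-2-en-1-ol | OC/C(Br)=C(/C)CO[Si](C)(C)C(C)(C)C | intermediate
26 | tert-butyl{[(2E)-3,4-dibromo-2-methylbut-2-en-1-yl]oxy}dimethylsilane | BrC/C(Br)=C(/C)CO[Si](C)(C)C(C)(C)C | intermediate
27 | 2-lithio derivative of 16 | C[C@H](C1([Li])SCCCS1)[C@H]2C=C[C@H](C)[C@@H](O[Si](C)(C)C(C)(C)C)C2 | intermediate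
28 | 2-[(2E)-2-bromo-4-[(tert-butyldimethylsilyl)oxy]-3-methylbut-2-en-1-yl]-2-{(1S)-1-[(1R,4S,5S)-5-[(tert-butyldimethylsilyl)oxy]-4-methylcyclohex-2-en-1-yl]ethyl}-1,3-dithiane | C[C@H](C1(C/C(Br)=C(/C)CO[Si](C)(C)C(C)(C)C)SCCCS1)[C@H]2C=C[C@H](C)[C@@H](O[Si](C)(C)C(C)(C)C)C2 | intermediate
29 | (2S,5E)-5-bromo-7-[(tert-butyldimethylsilyl)oxy]-2-[(1R,4S,5S)-5-[(tert-butyldimethylsilyl)oxy]-4-methylcyclohex-2-en-1-yl]-6-methylhept-5-en-3-one | C[C@H](C(=O)C/C(Br)=C(/C)CO[Si](C)(C)C(C)(C)C)[C@H]1C=C[C@H](C)[C@@H](O[Si](C)(C)C(C)(C)C)C1 | intermediate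
30 | (2S,3S,5E)-5-bromo-7-[(tert-butyldimethylsilyl)oxy]-2-[(1R,4S,5S)-5-[(tert-butyldimethylsilyl)oxy]-4-methylcyclohex-2-en-1-yl]-6-methylhept-5-en-3-ol | C[C@H]([C@@H](O)C/C(Br)=C(/C)CO[Si](C)(C)C(C)(C)C)[C@H]1C=C[C@H](C)[C@@H](O[Si](C)(C)C(C)(C)C)C1 | intermediate
31 | (3S,4aR,5S,6S,8E,8aR)-3-[(tert-butyldimethylsilyl)oxy]-8-{1-[(tert-butyldimethylsilyl)oxy]propan-2-ylidene}-2,5-dimethyl-3,4,4a,5,6,7,8,8a-octahydronaphthalen-6-ol | CC(C)(C)[Si](C)(C)O[C@H]1C[C@H]2[C@H](C)[C@@H](O)C/C(=C(/C)CO[Si](C)(C)C(C)(C)C)[C@H]2C=C1C | intermediate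
32 | (3S,4aR,5S,6S,8E,8aR)-8-(1-hydroxypropan-2-ylidene)-2,5-dimethyl-3,4,4a,5,6,7,8,8a-octahydronaphthalene-3,6-diol | O[C@H]1C[C@H]2[C@H](C)[C@@H](O)C/C(=C(/C)CO)[C@H]2C=C1C | intermediate
33 | (E)-2-[(3S,4aR,5S,6S,8aR)-3,6-dihydroxy-2,5-dimethyl-3,4,4a,5,6,7,8,8a-octahydronaphthalen-8-ylidene]propyl formate | O[C@H]1C[C@H]2[C@H](C)[C@@H](O)C/C(=C(/C)COC=O)[C@H]2C=C1C | intermediate
34 | (E)-2-[(3S,4aR,5S,6S,8aR)-3,6-diacetoxy-2,5-dimethyl-3,4,4a,5,6,7,8,8a-octahydronaphthalen-8-ylidene]propyl formate (CNP0262962.2) | CC(=O)O[C@H]1C[C@H]2[C@H](C)[C@@H](OC(C)=O)C/C(=C(/C)COC=O)[C@H]2C=C1C | target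

**Totals**
Total step count: 24.
Longest linear sequence: 16 steps (steps 1–9, then 18–24). The second branch (steps 10–17, then 18–24) is 15 steps.

**Steps most likely to fail, with fallbacks**

Step 7 (Ireland–Claisen). The rearrangement needs a ring conformer with three axial substituents, and the chair/boat preference of the ester enolate decides the methyl-bearing centre. The fallback sets out from 9 and comes back at 15. Copper-catalysed O-vinylation of 9 with (Z)-1-iodoprop-1-ene (CuI, 3,4,7,8-tetramethyl-1,10-phenanthroline, Cs2CO3, toluene, 80 °C) gives the (Z)-prop-1-enyl ether F1. Heating F1 to 120–140 °C triggers an aliphatic Claisen rearrangement through a chair with the methyl group pointing away from the ring, which gives aldehyde 15 directly with the same two centres and bypasses 11–14.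

Step 18 (alkylation of a hindered 2-sec-alkyl dithiane). The fallback sets out from 15 and comes back at 32; it also avoids steps 19–21. The dianion of methyl 2-methyl-3-oxobutanoate (made from methyl 3-oxobutanoate and MeI; NaH then n-BuLi, THF) adds to aldehyde 15 under Felkin–Anh control to give the δ-hydroxy-β-keto ester F2 with the required carbinol configuration. Aqueous NaOH then HCl closes it to the hydroxypyranone F3. CBr4/PPh3 converts F3 into the bromolactone F4, in which the ring fixes the alkene geometry. Excess i-Bu2AlH opens F4 to the bromo diol F5. The Heck conditions of step 21 turn F5 into the bicyclic diol F6, and Bu4NF removes the remaining silyl group to give 32.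

Step 20 (catalyst-controlled reduction against the substrate's Felkin–Anh bias). The fallback sets out from 29 and comes back at 30. LiBH(s-Bu)3 (THF, −78 °C) reduces 29 with the substrate's own preference to the 3R alcohol F7. Mitsunobu inversion (4-nitrobenzoic acid, PPh3, DIAD) gives the 3S 4-nitrobenzoate F8, and K2CO3 in MeOH releases 30.

**Further compounds**
F1 | step 7 | tert-butyldimethyl{[(1S,2S,3R)-2-methyl-3-[(1Z)-prop-1-en-1-yloxy]cyclohex-4-en-1-yl]oxy}silane | C/C=C\O[C@@H]1C=CC[C@H](O[Si](C)(C)C(C)(C)C)[C@H]1C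
F2 | step 18 | methyl (5S,6S)-6-[(1R,4S,5S)-5-[(tert-butyldimethylsilyl)oxy]-4-methylcyclohex-2-en-1-yl]-5-hydroxy-2-methyl-3-oxoheptanoate (C2 epimers) | COC(=O)C(C)C(=O)C[C@H](O)[C@@H](C)[C@H]1C=C[C@H](C)[C@@H](O[Si](C)(C)C(C)(C)C)C1
F3 | step 18 | (6S)-6-{(1S)-1-[(1R,4S,5S)-5-[(tert-butyldimethylsilyl)oxy]-4-methylcyclohex-2-en-1-yl]ethyl}-4-hydroxy-3-methyl-5,6-dihydro-2H-pyran-2-one | CC1=C(O)C[C@H](OC1=O)[C@@H](C)[C@H]2C=C[C@H](C)[C@@H](O[Si](C)(C)C(C)(C)C)C2
F4 | step 18 | (6S)-4-bromo-6-{(1S)-1-[(1R,4S,5S)-5-[(tert-butyldimethylsilyl)oxy]-4-methylcyclohex-2-en-1-yl]ethyl}-3-methyl-5,6-dihydro-2H-pyran-2-one | CC1=C(Br)C[C@H](OC1=O)[C@@H](C)[C@H]2C=C[C@H](C)[C@@H](O[Si](C)(C)C(C)(C)C)C2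
F5 | step 18 | (2S,3S,5E)-5-bromo-2-[(1R,4S,5S)-5-[(tert-butyldimethylsilyl)oxy]-4-methylcyclohex-2-en-1-yl]-6-methylhept-5-ene-3,7-diol | C[C@H]([C@@H](O)C/C(Br)=C(/C)CO)[C@H]1C=C[C@H](C)[C@@H](O[Si](C)(C)C(C)(C)C)C1
F6 | step 18 | (3S,4aR,5S,6S,8E,8aR)-3-[(tert-butyldimethylsilyl)oxy]-8-(1-hydroxypropan-2-ylidene)-2,5-dimethyl-3,4,4a,5,6,7,8,8a-octahydronaphthalen-6-ol | CC(C)(C)[Si](C)(C)O[C@H]1C[C@H]2[C@H](C)[C@@H](O)C/C(=C(/C)CO)[C@H]2C=C1C
F7 | step 20 | (2S,3R,5E)-5-bromo-7-[(tert-butyldimethylsilyl)oxy]-2-[(1R,4S,5S)-5-[(tert-butyldimethylsilyl)oxy]-4-methylcyclohex-2-en-1-yl]-6-methylhept-5-en-3-ol | C[C@H]([C@H](O)C/C(Br)=C(/C)CO[Si](C)(C)C(C)(C)C)[C@H]1C=C[C@H](C)[C@@H](O[Si](C)(C)C(C)(C)C)C1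
F8 | step 20 | (2S,3S,5E)-5-bromo-7-[(tert-butyldimethylsilyl)oxy]-2-[(1R,4S,5S)-5-[(tert-butyldimethylsilyl)oxy]-4-methylcyclohex-2-en-1-yl]-6-methylhept-5-en-3-yl 4-nitrobenzoate | C[C@H]([C@@H](OC(=O)c1ccc(cc1)[N+](=O)[O-])C/C(Br)=C(/C)CO[Si](C)(C)C(C)(C)C)[C@H]2C=C[C@H](C)[C@@H](O[Si](C)(C)C(C)(C)C)C2
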